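## Structural features

The target is an achiral tetra-aryl compound of the bibenzyl class. Ring A (pentasubstituted) and ring B (a 3-methoxyphenyl ring) are joined by a saturated two-carbon bridge from C1 of ring A to C1' of ring B. Ring A carries the hydroxyl on C3, the methoxyl on C5 and its only hydrogen on C4. C2 and C6 each bear a 4-hydroxybenzyl group through the diarylmethane carbons C7 and C7'. There is no stereocentre, so nothing has to be set or guarded against epimerisation. The fragile parts are the three free phenols, which oxidise easily under basic aerobic conditions, and the two diarylmethane methylenes, which are doubly benzylic and can release a 4-hydroxybenzyl cation again under hot strong acid. The real difficulty is positional. C1, C2 and C6 form a contiguous, fully substituted array, C4 must stay free although it lies between two oxygens, and the two oxygens of ring A must end up different. The key step uses the fact that C2 and C6 are each ortho to one ring A oxygen and para to the other, which makes them the preferred sites for a soft benzylic cation. C4 is ortho to both oxygens and is also activated, so the plan rests on a preference among three nucleophilic carbons, not on a blocked position.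

## Logic of the disconnections

**10 ⇒ 5 + two molecules of 6.** The bonds cut are C2–C7 and C6–C7'. They join the two carbons of ring A that are para to an oxygen to benzylic carbons that become electrophilic as soon as 6 loses water to give 7. The cut removes fourteen carbons and two rings in one operation. It leads back to 5, in which the bridge and the OH/OMe distinction are already in place, so no protecting group is needed. The demand on the forward step is site control: 5 must take up 7 twice, through 8 or 9, at C2 and C6 and not at C4, and must stop after the second alkylation.

**5 ⇒ 3.** No skeletal bond is cut. The saturated bridge is traced back to a triple bond, because an sp carbon on ring A opens a cross-coupling disconnection between two simple arenes. The gain is that both bridge carbons arrive with ring B. The forward step must saturate the alkyne completely, through 4, without touching the arenes or the aryl C–O bonds.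

**3 ⇒ 1 + 2.** The bond cut is C1 of ring A to the alkyne carbon. The three substituents of ring A in 3 are mutually meta, a pattern that electrophilic substitution cannot build, so it is bought ready-made in 1. The other half, 2, already holds ring B and both bridge carbons. The forward coupling must tolerate a free phenol and an electron-rich aryl bromide and must not consume 2 by oxidative dimerisation.

## Other disconnections considered

**Alternative 1:** The cut removes both bonds of the bridge to the rings (C1–Cα and Cβ–C1'). The pieces are the fully substituted ring A bromide A1, the vinylboronic ester A2 and the ring B triflate A3.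

- Forward key step: halogen–lithium exchange on A1 and addition of the aryllithium to A2 would give a boron ate complex. A palladium catalyst carrying a ferrocenyl bisphosphine, after oxidative addition to A3, would trigger migration of the ring A aryl from boron to Cα while ring B is delivered to Cβ. The product would be the racemic benzylic boronate A4. Removal of boron from Cα and hydrogenolysis of three benzyl ethers would then lead to 10.
- In its favour: the two bridge bonds form with complete positional certainty and ring B enters last, so analogues would be easy. On the certainty of the bridge construction it is better than the chosen plan. It is equal in building no ring and leaving no stereocentre in the end.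
- Against it, structure: A1 already needs both 4-benzyloxybenzyl groups ortho to the bromine. These would most plausibly come from a double benzylation of 1, a ring made less nucleophilic by bromine. The regiochemical problem of the chosen plan is therefore moved, not removed.
- Against it, mechanism: the migrating aryl is flanked by two benzyl groups, which burdens both ate-complex formation and the 1,2-shift. The aryllithium also sits next to far more acidic diarylmethane C–H bonds, so proton transfer can compete. The stereocentre formed at Cα is erased at once.
- Step economy: protection, key step, deboronation and deprotection after the synthesis of A1 add up to at least six steps against three. It also needs an organolithium at low temperature where the chosen plan needs catalytic acid.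

**Alternative 2:** The cut goes through ring A itself (C1–C6 and C4–C5). The ring would be assembled from the benzylmalonate A5 and the enone A6.

- Forward key step: under an alkoxide base the anion of A5 would add to the β-carbon of A6, and the methyl ketone enolate so released would close the ring on a malonate ester by a Claisen condensation. The product would be the keto ester A7 as a diastereomer mixture. Loss of the ester would give the symmetric dione A8 and dehydrogenation the symmetric resorcinol A9. Monomethylation and hydrogenolysis would follow.
- In its favour: every substituent of ring A is placed by the connectivity of acyclic precursors, so C4 cannot be benzylated. On positional control it is better than the chosen plan. The symmetry of A8 and A9 makes the two hydroxyls equivalent, so the methylation raises no regiochemical question, which is an equal footing with the ready-made OH/OMe pattern of 5.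
- Against it, mechanism: the Michael addition must create a quaternary carbon next to a tertiary one on an α,β-disubstituted enone. It would be slow and reversible, and γ-deprotonation of A6 would compete.
- Against it, structure: the ring is formed at the wrong oxidation level. Dehydrogenation must be done in the presence of benzyl ethers and oxidisable diarylmethane carbons. Monomethylation of A9 is statistical.
- Step economy: about three steps to A5 and A6 and five more after them, against three in all.

**Alternative 3:** The cut is at C1–C2 and C1–C6. C1 is brought in as the carbonyl carbon of the cinnamoyl Weinreb amide A11 and is stitched between the two outer α-carbons of the symmetric diketone A10.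

- Forward key step: the dianion of A10, made with a lithium amide base, would be acylated at one outer α-carbon by A11 to give the triketone A12. Aqueous hydroxide would then drive an intramolecular aldol condensation of the other outer α-carbon onto the same carbonyl, giving the stilbene A13 directly at the aromatic oxidation level. Monomethylation of one of the two equivalent hydroxyls and a single hydrogenation (alkene and both benzyl ethers) would lead to 10.
- In its favour: like alternative 2 it leaves C4 free by construction, so it is better than the chosen plan on positional control. Unlike alternative 2 it needs no oxidation. It is the equal of the chosen plan in being biomimetic; it copies the polyketide origin of ring A where the chosen plan copies the late benzylation.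
- Against it, mechanism: a dianion may add to the unsaturated amide in the conjugate sense. A12 can also close through oxygen, by oxa-Michael addition to the styryl double bond or by cyclodehydration to a pyranone. The aldol must attack a carbonyl that is part of an enolised β-diketone and is flanked by a benzyl-bearing carbon.
- Against it, structure and step economy: the statistical monomethylation returns. A10 and A11 each need about two steps, for a total near seven, with cryogenic strong base.

Key step: step 3

Assumption: the locants of the target name are read as 3-hydroxy-5,3'-dimethoxy (hydroxyl on C3 and methoxyl on C5 of ring A, methoxyl on C3' of ring B). This is the only reading in which C3 carries a single substituent, and it is the constitution encoded by the SMILES string.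

## Route

Step 1
Reactants: 1 3-bromo-5-methoxyphenol; 2 3-ethynylanisole
Product: 3 3-methoxy-5-[(3-methoxyphenyl)ethynyl]phenol
Conditions: 2 (1.2 equiv), PdCl2(PPh3)2 (3 mol %), CuI (5 mol %), Et3N/DMF (1:1), degassed, Ar, 70 °C
Reagents that add atoms: none
Why: Sonogashira coupling: zerovalent palladium inserts into the C–Br bond of 1, the copper acetylide of 2 transmetallates and reductive elimination forms the aryl–alkynyl bond. The bromine is meta to both oxygens, so oxidative addition is not strongly retarded, and with no ortho hydroxyl there is no path to a benzofuran. The free phenol is tolerated under amine base, and degassing limits Glaser dimerisation of 2.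

Step 2
Reactants: 3 3-methoxy-5-[(3-methoxyphenyl)ethynyl]phenol
Product: 5 3-hydroxy-5,3'-dimethoxybibenzyl, via (Z)-3-hydroxy-5,3'-dimethoxystilbene 4 (not isolated)
Conditions: H2 (1 atm), 10% Pd/C, EtOAc/MeOH (1:1), rt
Reagents that add atoms: none
Why: Heterogeneous catalytic hydrogenation: two successive syn additions of hydrogen on the palladium surface take the alkyne through 4 to the saturated bridge. The arenes and the aryl C–O bonds are inert at ambient pressure and temperature, and no stereocentre results.

Step 3
Reactants: 5 3-hydroxy-5,3'-dimethoxybibenzyl; 6 4-hydroxybenzyl alcohol (two molecules enter the product)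
Product: 10 2,6-bis(4-hydroxybenzyl)-3-hydroxy-5,3'-dimethoxybibenzyl, via p-quinone methide 7 (not isolated), via 6-(4-hydroxybenzyl) monoadduct 8 (not isolated), via 2-(4-hydroxybenzyl) monoadduct 9 (not isolated)
Conditions: 6 (2.3 equiv, added over 8 h as a dioxane solution), TsOH·H2O (0.2 equiv), 1,4-dioxane, 60 °C, Ar; NaHCO3 quench, then silica and reversed-phase chromatography
Reagents that add atoms: none
Why: Twofold Friedel–Crafts alkylation by a p-quinone methide: TsOH protonates the benzylic hydroxyl of 6, water leaves, and the resulting 4-hydroxybenzyl cation (O-protonated 7) is attacked at its exocyclic carbon by C6 or C2 of ring A of 5; loss of a proton from the arenium ion restores the arene and gives 8 or 9, each of which repeats the sequence at its remaining para-activated carbon, so that both converge on 10. The closest known reaction type is the acid-promoted C-benzylation of resorcinol- and phloroglucinol-type phenols by hydroxybenzyl alcohols. No ring closes and no stereocentre is formed, so neither a mode of closure nor stereocontrol has to be specified. The step needs chemoselectivity for ring A and site selectivity for C2 and C6 over C4. Ring A has two oxygen donors in a 1,3-relation and is by far the most nucleophilic arene present, whereas ring B, 6 and the phenol rings just attached have one donor each. Attack at C2 or C6 leads to an arenium ion stabilised by a para and an ortho oxygen, attack at C4 to one stabilised by two ortho oxygens only and approached between two solvated oxygen substituents, which is why 5-alkylresorcinol ethers are usually substituted next to the alkyl chain first; this is a preference and not a block. O-Benzylation and ether formation from 6 are reversible under the acid and drain into the C–C products, and slow addition keeps 7 scarce, which holds back self-condensation of 6 and a third benzylation at C4.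

## Compound list

1 | 3-bromo-5-methoxyphenol | COc1cc(O)cc(Br)c1 | starting material
2 | 3-ethynylanisole (1-ethynyl-3-methoxybenzene) | COc1cccc(C#C)c1 | starting material
3 | 3-methoxy-5-[(3-methoxyphenyl)ethynyl]phenol | COc1cccc(C#Cc2cc(O)cc(OC)c2)c1 | intermediate
4 | (Z)-3-hydroxy-5,3'-dimethoxystilbene | COc1cccc(/C=C\c2cc(O)cc(OC)c2)c1 | intermediate (not isolated)
5 | 3-hydroxy-5,3'-dimethoxybibenzyl | COc1cccc(CCc2cc(O)cc(OC)c2)c1 | intermediate
6 | 4-hydroxybenzyl alcohol | OCc1ccc(O)cc1 | starting material
7 | p-quinone methide (4-methylidenecyclohexa-2,5-dien-1-one) | C=C1C=CC(=O)C=C1 | intermediate (not isolated)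
8 | 6-(4-hydroxybenzyl)-3-hydroxy-5,3'-dimethoxybibenzyl | COc1cccc(CCc2cc(O)cc(OC)c2Cc2ccc(O)cc2)c1 | intermediate (not isolated)
9 | 2-(4-hydroxybenzyl)-3-hydroxy-5,3'-dimethoxybibenzyl | COc1cccc(CCc2cc(OC)cc(O)c2Cc2ccc(O)cc2)c1 | intermediate (not isolated)
10 | 2,6-bis(4-hydroxybenzyl)-3-hydroxy-5,3'-dimethoxybibenzyl | COc1cccc(CCc2c(Cc3ccc(O)cc3)c(O)cc(OC)c2Cc2ccc(O)cc2)c1 | target

## Step count and least certain steps

Total step count: 3. Longest linear sequence: 3 steps (1 and 2 to 3, then 5, then 10).

**Step 3 (key step).** What is most likely to go wrong is insufficient discrimination among the three activated carbons of ring A, together with over-alkylation. C4 is ortho to both oxygens, and each benzylation makes ring A richer. The result would be a statistical mixture of mono-, bis- and tris-adducts that is hard to separate. Oligomerisation of the quinone methide with its own precursor can also outrun capture by ring A.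

Fallback, setting out from 5 and coming back at 10: the regiochemistry is fixed by halogen instead of by electronic preference.
- O-Benzylation of 5 (BnBr, K2CO3, DMF, rt) should give 3-benzyloxy-5,3'-dimethoxybibenzyl F1.
- Twofold bromination (NBS, 2.0 equiv, MeCN, 0 °C) is expected to place both bromines para to the two alkoxy groups, the usual pattern of 3,5-dialkoxytoluenes, and give 3-benzyloxy-2,6-dibromo-5,3'-dimethoxybibenzyl F2.
- A double Negishi coupling with (4-benzyloxybenzyl)zinc chloride, prepared from 4-benzyloxybenzyl chloride with Zn and LiCl in THF, under Pd(OAc)2/SPhos at 60 °C should give 3-benzyloxy-2,6-bis(4-benzyloxybenzyl)-5,3'-dimethoxybibenzyl F3.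
- Hydrogenolysis of the three benzyl ethers (H2, 10% Pd/C, EtOAc/MeOH, rt) would return the route at 10.

**Step 1.** What is most likely to go wrong is copper-mediated oxidative dimerisation of the alkyne running ahead of a slow oxidative addition. The bromide is electron-rich and its phenol is partly deprotonated by the amine, so conversion may stall while 2 is consumed.

Fallback, setting out from 2 (with 1) and coming back at 5: the bridge is made as an alkene by a copper-free Suzuki–Miyaura coupling.
- Hydroboration of 2 with pinacolborane (Cp2Zr(H)Cl 5 mol %, Et3N 10 mol %, 60 °C) should give (E)-2-[2-(3-methoxyphenyl)ethenyl]-4,4,5,5-tetramethyl-1,3,2-dioxaborolane F4.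
- Coupling with 1 (PdCl2(dppf), K2CO3, dioxane/H2O, 80 °C) should give (E)-3-hydroxy-5,3'-dimethoxystilbene F5.
- Hydrogenation under the conditions of step 2 would give 5.

**Step 2.** What is most likely to go wrong is stalling at the stilbene stage through poisoning of the palladium surface by copper, phosphine or ammonium halide residues carried over from step 1. Forcing the conditions to overcome this could start to saturate an electron-rich ring.

Fallback, setting out from 1 and coming back at 5: the bridge is brought in already saturated, so no reduction is needed.
- Hydroboration of 3-vinylanisole with 9-borabicyclo[3.3.1]nonane (THF, 0 °C to rt) should give 9-[2-(3-methoxyphenyl)ethyl]-9-borabicyclo[3.3.1]nonane F6.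
- This would be coupled in the same flask with 1 by a B-alkyl Suzuki–Miyaura reaction (PdCl2(dppf), aqueous K3PO4, THF/DMF, 65 °C) to give 5 directly.

## Further compounds

F1 | step 3 | 3-benzyloxy-5,3'-dimethoxybibenzyl | COc1cccc(CCc2cc(OCc3ccccc3)cc(OC)c2)c1
F2 | step 3 | 3-benzyloxy-2,6-dibromo-5,3'-dimethoxybibenzyl | COc1cccc(CCc2c(Br)c(OCc3ccccc3)cc(OC)c2Br)c1
F3 | step 3 | 3-benzyloxy-2,6-bis(4-benzyloxybenzyl)-5,3'-dimethoxybibenzyl | COc1cccc(CCc2c(Cc3ccc(OCc4ccccc4)cc3)c(OCc3ccccc3)cc(OC)c2Cc2ccc(OCc3ccccc3)cc2)c1
F4 | step 1 | (E)-2-[2-(3-methoxyphenyl)ethenyl]-4,4,5,5-tetramethyl-1,3,2-dioxaborolane | COc1cccc(/C=C/B2OC(C)(C)C(C)(C)O2)c1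
F5 | step 1 | (E)-3-hydroxy-5,3'-dimethoxystilbene | COc1cccc(/C=C/c2cc(O)cc(OC)c2)c1
F6 | step 2 | 9-[2-(3-methoxyphenyl)ethyl]-9-borabicyclo[3.3.1]nonane | COc1cccc(CCB2C3CCCC2CCC3)c1
A1 | alternative 1 | 2-bromo-1,3-bis(4-benzyloxybenzyl)-4-benzyloxy-6-methoxybenzene | COc1cc(OCc2ccccc2)c(Cc2ccc(OCc3ccccc3)cc2)c(Br)c1Cc1ccc(OCc2ccccc2)cc1
A2 | alternative 1 | vinylboronic acid pinacol ester (4,4,5,5-tetramethyl-2-vinyl-1,3,2-dioxaborolane) | C=CB1OC(C)(C)C(C)(C)O1
A3 | alternative 1 | 3-methoxyphenyl trifluoromethanesulfonate | COc1cccc(OS(=O)(=O)C(F)(F)F)c1
A4 | alternative 1 | 2-{1-[3-benzyloxy-2,6-bis(4-benzyloxybenzyl)-5-methoxyphenyl]-2-(3-methoxyphenyl)ethyl}-4,4,5,5-tetramethyl-1,3,2-dioxaborolane (racemic) | COc1cccc(CC(B2OC(C)(C)C(C)(C)O2)c2c(Cc3ccc(OCc4ccccc4)cc3)c(OCc3ccccc3)cc(OC)c2Cc2ccc(OCc3ccccc3)cc2)c1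
A5 | alternative 2 | dimethyl 2-(4-benzyloxybenzyl)malonate | COC(=O)C(Cc1ccc(OCc2ccccc2)cc1)C(=O)OC
A6 | alternative 2 | (E)-3-(4-benzyloxybenzyl)-6-(3-methoxyphenyl)hex-3-en-2-one | CC(=O)/C(Cc1ccc(OCc2ccccc2)cc1)=C/CCc1cccc(OC)c1
A7 | alternative 2 | methyl 1,3-bis(4-benzyloxybenzyl)-2-[2-(3-methoxyphenyl)ethyl]-4,6-dioxocyclohexane-1-carboxylate (mixture of diastereomers) | COC(=O)C1(Cc2ccc(OCc3ccccc3)cc2)C(CCc2cccc(OC)c2)C(Cc2ccc(OCc3ccccc3)cc2)C(=O)CC1=O
A8 | alternative 2 | 4,6-bis(4-benzyloxybenzyl)-5-[2-(3-methoxyphenyl)ethyl]cyclohexane-1,3-dione (mixture of diastereomers) | COc1cccc(CCC2C(Cc3ccc(OCc4ccccc4)cc3)C(=O)CC(=O)C2Cc2ccc(OCc3ccccc3)cc2)c1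
A9 | alternative 2 | 2,6-bis(4-benzyloxybenzyl)-3,5-dihydroxy-3'-methoxybibenzyl | COc1cccc(CCc2c(Cc3ccc(OCc4ccccc4)cc3)c(O)cc(O)c2Cc2ccc(OCc3ccccc3)cc2)c1
A10 | alternative 3 | 1,7-bis(4-benzyloxyphenyl)heptane-3,5-dione | O=C(CCc1ccc(OCc2ccccc2)cc1)CC(=O)CCc1ccc(OCc2ccccc2)cc1
A11 | alternative 3 | (E)-N-methoxy-N-methyl-3-(3-methoxyphenyl)prop-2-enamide | COc1cccc(/C=C/C(=O)N(C)OC)c1
A12 | alternative 3 | (E)-4-(4-benzyloxybenzyl)-9-(4-benzyloxyphenyl)-1-(3-methoxyphenyl)non-1-ene-3,5,7-trione (racemic, keto form) | COc1cccc(/C=C/C(=O)C(Cc2ccc(OCc3ccccc3)cc2)C(=O)CC(=O)CCc2ccc(OCc3ccccc3)cc2)c1
A13 | alternative 3 | (E)-2,6-bis(4-benzyloxybenzyl)-3,5-dihydroxy-3'-methoxystilbene | COc1cccc(/C=C/c2c(Cc3ccc(OCc4ccccc4)cc3)c(O)cc(O)c2Cc2ccc(OCc3ccccc3)cc2)c1
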